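**Plan**

Feature: ring C is a six-membered oxygen heterocycle fused to arene ring A. O1–C8a–C4a–C4 is therefore the skeleton of an ortho-quinone methide (a 1-oxadiene), and C2–C3 is the former vinyl group of a ring B styrene (flavanone numbering).
Cuts: the C4 ketone goes back to a C4 methyl ether, then O1–C2 and C3–C4 are cut together. Behind that lie the vinyl C=C, the O–CMe2 and aryl–CH= bonds of the dimethylpyran (ring D), and the two aryl–prenyl bonds.
Forward, ring B half: 4-hydroxybenzaldehyde is ortho-prenylated, ring D is closed by a propargyl ether rearrangement, and the aldehyde is methylenated.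
Forward, ring A half: 2,4-dihydroxybenzaldehyde is prenylated at C3 and silylated at O4.
Union: both halves and trimethyl orthoformate give ring C, the last ring, in one [4+2] step. Oxidation at C4 and desilylation end the route.
Stereochemistry: C2 (S), the only stereocentre of the target, comes from a chiral BINOL-derived phosphoric acid bound to the quinone methide. The auxiliary C4 centre disappears in the oxidation.

Key step: step 7

Assumption: no close precedent fixes the sense of induction of the chiral acid in step 7, so the catalyst enantiomer that delivers the 2S series is identified in the first analysis and the route is written for it.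

**Route**

Step 1
Reactants: 1 4-hydroxybenzaldehyde; 2 prenyl bromide (1-bromo-3-methylbut-2-ene)
Product: 3 4-hydroxy-3-(3-methylbut-2-enyl)benzaldehyde
Conditions: 2 (1.0 equiv), KOH (aq, 1.5 equiv), rt
Reagents that add atoms: prenyl bromide (2), CC(C)=CCBr
Why: C-alkylation of an ambident phenoxide: in water the oxygen is masked by hydrogen bonding, so the allylic bromide is taken up partly at the ortho carbon, a long-used direct ortho-prenylation of this aldehyde; the O-prenyl ether and diprenylated material are removed by chromatography.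

Step 2
Reactants: 3 4-hydroxy-3-(3-methylbut-2-enyl)benzaldehyde; 4 3-chloro-3-methylbut-1-yne
Product: 5 4-[(2-methylbut-3-yn-2-yl)oxy]-3-(3-methylbut-2-enyl)benzaldehyde
Conditions: 4 (1.3 equiv), DBU (1.4 equiv), CuCl2·2H2O (1 mol %), MeCN, 0 °C
Reagents that add atoms: 3-chloro-3-methylbut-1-yne (4), C#CC(C)(C)Cl
Why: Copper-catalysed O-propargylation of a phenol with a tertiary propargylic chloride, which works well for electron-poor and ortho-substituted phenols and runs far below the temperature at which the ether rearranges.

Step 3
Reactants: 5 4-[(2-methylbut-3-yn-2-yl)oxy]-3-(3-methylbut-2-enyl)benzaldehyde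
Product: 6 2,2-dimethyl-8-(3-methylbut-2-enyl)-2H-chromene-6-carbaldehyde
Conditions: PhNEt2, 190 °C, N2
Reagents that add atoms: none
Why: Aromatic propargyl Claisen rearrangement to the only free ortho position, then 1,5-hydrogen shift and oxa-6π electrocyclisation, the standard 2,2-dimethylchromene synthesis; migration to the prenyl-bearing ortho carbon is reversible and unproductive.

Step 4
Reactants: 6 2,2-dimethyl-8-(3-methylbut-2-enyl)-2H-chromene-6-carbaldehyde
Product: 7 2,2-dimethyl-8-(3-methylbut-2-enyl)-6-vinyl-2H-chromene
Conditions: Ph3PCH3Br, KOtBu, THF, 0 °C to rt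
Reagents that add atoms: methyltriphenylphosphonium bromide, C[P+](c1ccccc1)(c1ccccc1)c1ccccc1.[Br-]
Why: Wittig methylenation of an aromatic aldehyde with the non-stabilised ylide, with no other electrophilic group present; the electron-rich styrene is kept cold with a trace of BHT and used soon.

Step 5
Reactants: 8 2,4-dihydroxybenzaldehyde; 2 prenyl bromide
Product: 9 2,4-dihydroxy-3-(3-methylbut-2-enyl)benzaldehyde
Conditions: 2 (1.0 equiv), KOH (aq), 0 °C to rt
Reagents that add atoms: prenyl bromide (2), CC(C)=CCBr
Why: Phenoxide C-alkylation in water: the resorcinol-type anion is most nucleophilic at C3 between the two oxygens, which makes this the known one-step entry to the 3-prenyl aldehyde; the C5 and O-alkylated isomers are separated by chromatography.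

Step 6
Reactants: 9 2,4-dihydroxy-3-(3-methylbut-2-enyl)benzaldehyde
Product: 10 4-(tert-butyldimethylsilyloxy)-2-hydroxy-3-(3-methylbut-2-enyl)benzaldehyde
Conditions: TBSCl (1.05 equiv), imidazole, CH2Cl2, 0 °C
Reagents that add atoms: tert-butyldimethylsilyl chloride, CC(C)(C)[Si](C)(C)Cl
Why: Selective phenol silylation: the 2-OH is held in a hydrogen bond to the formyl oxygen and is much less nucleophilic, so one equivalent of silyl chloride should react at the 4-OH only.

Step 7
Reactants: 10 4-(tert-butyldimethylsilyloxy)-2-hydroxy-3-(3-methylbut-2-enyl)benzaldehyde; 7 2,2-dimethyl-8-(3-methylbut-2-enyl)-6-vinyl-2H-chromene; 11 trimethyl orthoformate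
Product: 14 (2S,4S)-7-(tert-butyldimethylsilyloxy)-2-[2,2-dimethyl-8-(3-methylbut-2-enyl)-2H-chromen-6-yl]-4-methoxy-8-(3-methylbut-2-enyl)chroman (2,4-cis 4-methoxyflavan), via dimethyl acetal 12 (not isolated), via methoxy ortho-quinone methide 13 (not isolated)
Conditions: HC(OMe)3 (1.5 equiv), TRIP [3,3'-bis(2,4,6-triisopropylphenyl)-BINOL hydrogen phosphate] (10 mol %, enantiomer giving (2S,4S)-14), 5 Å MS, PhMe, rt; then 7 (1.3 equiv), −30 °C
Reagents that add atoms: trimethyl orthoformate (11), COC(OC)OC
Why: Proposed new method: the acid first turns 10 and orthoformate 11 into acetal 12, which loses methanol to give the (E)-methoxy ortho-quinone methide 13, present mostly in its protonated form, an aryl oxocarbenium ion whose phenolic O–H is hydrogen-bonded to the chiral phosphate. This 1-oxadiene (O1=C8a–C4a=C4) takes up the vinyl group of 7 in an asynchronous inverse-demand hetero-Diels–Alder reaction in which the CH2 terminus bonds to C4 ahead of the capture of the developing para-alkoxybenzylic cation by O1, so that ring C closes by an intermolecular [4+2] cycloaddition (O1–C2 and C3–C4 formed in one operation) with the aryl group at C2. The closest known reaction types are the racemic acid-promoted union of salicylaldehydes, orthoformates and styrenes to 4-alkoxyflavans, the chiral phosphoric acid catalysed [4+2] cycloadditions of ortho-quinone methides with hydrogen-bonding styrenes, and the intramolecular cycloaddition of alkoxy ortho-quinone methides under confined chiral Brønsted acids, and what is new is the enantioselective intermolecular use of a styrene that offers no hydrogen-bond donor. C4 is set by the face of 13 that the 3,3'-aryl groups of the bound phosphate leave open, and C2 follows from C4 through the endo transition state, which puts the 2-aryl and 4-methoxy groups cis and both pseudo-equatorial. The step needs chemoselectivity for the vinyl group, which is secured because this is the only monosubstituted alkene and is pushed by the para chromene oxygen, whereas C3 of the chromene is shielded by the adjacent CMe2 group and the prenyl alkenes lack aryl conjugation, and the weak acid at low temperature should leave the ortho-prenylphenol, the silyl ether and the styrene itself untouched. A trans isomer formed on the same quinone methide face would carry 2R, so it is removed by chromatography before C4 is oxidised.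

Step 8
Reactants: 14 (2S,4S)-2,4-cis 4-methoxyflavan silyl ether
Product: 15 (2S)-7-(tert-butyldimethylsilyloxy)-2-[2,2-dimethyl-8-(3-methylbut-2-enyl)-2H-chromen-6-yl]-8-(3-methylbut-2-enyl)chroman-4-one
Conditions: DDQ (1.2 equiv), CH2Cl2/pH 7 phosphate buffer (10:1), 0 °C
Reagents that add atoms: water, O
Why: DDQ oxidation of an electron-rich benzylic ether, the chemistry of PMB and DMB ether cleavage and of the C4 dehydrogenation of 7-oxygenated chromans: the pseudo-axial C4–H is lost as hydride to give an oxocarbenium ion stabilised by OMe, O1 and O7, water adds and the hemiketal expels methanol, while C2 is not touched and prenyl groups whose neighbouring oxygens are all etherified should react far more slowly.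

Step 9
Reactants: 15 (2S)-7-silyloxyflavanone
Product: 16 (2S)-7-hydroxy-2-[2,2-dimethyl-8-(3-methylbut-2-enyl)-2H-chromen-6-yl]-8-(3-methylbut-2-enyl)chroman-4-one (CNP0110366.1)
Conditions: Bu4NF (1.1 equiv), AcOH (1.2 equiv), THF, 0 °C; pH 7 buffer work-up
Reagents that add atoms: none
Why: Fluoride cleavage of an aryl silyl ether para to a ketone is fast at 0 °C, and the acetic acid buffer keeps the medium from turning basic, so the retro-oxa-Michael opening to the chalcone that would racemise C2 should not set in.

**Compound list**

1 | 4-hydroxybenzaldehyde | O=Cc1ccc(O)cc1 | starting material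
2 | prenyl bromide (1-bromo-3-methylbut-2-ene) | CC(C)=CCBr | starting material
3 | 4-hydroxy-3-(3-methylbut-2-enyl)benzaldehyde | O=Cc1ccc(O)c(CC=C(C)C)c1 | intermediate
4 | 3-chloro-3-methylbut-1-yne | C#CC(C)(C)Cl | starting material
5 | 4-[(2-methylbut-3-yn-2-yl)oxy]-3-(3-methylbut-2-enyl)benzaldehyde | O=Cc1ccc(OC(C)(C)C#C)c(CC=C(C)C)c1 | intermediate
6 | 2,2-dimethyl-8-(3-methylbut-2-enyl)-2H-chromene-6-carbaldehyde | O=Cc1cc(CC=C(C)C)c2OC(C)(C)C=Cc2c1 | intermediate
7 | 2,2-dimethyl-8-(3-methylbut-2-enyl)-6-vinyl-2H-chromene | C=Cc1cc(CC=C(C)C)c2OC(C)(C)C=Cc2c1 | intermediate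
8 | 2,4-dihydroxybenzaldehyde | O=Cc1ccc(O)cc1O | starting material
9 | 2,4-dihydroxy-3-(3-methylbut-2-enyl)benzaldehyde | O=Cc1ccc(O)c(CC=C(C)C)c1O | intermediate
10 | 4-(tert-butyldimethylsilyloxy)-2-hydroxy-3-(3-methylbut-2-enyl)benzaldehyde | O=Cc1ccc(O[Si](C)(C)C(C)(C)C)c(CC=C(C)C)c1O | intermediate
11 | trimethyl orthoformate | COC(OC)OC | starting material
12 | dimethyl acetal of 10, formed in the flask | COC(OC)c1ccc(O[Si](C)(C)C(C)(C)C)c(CC=C(C)C)c1O | intermediate
13 | (E)-methoxy ortho-quinone methide derived from 12, formed in the flask | CO/C=C1\C=CC(O[Si](C)(C)C(C)(C)C)=C(CC=C(C)C)C1=O | intermediate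
14 | (2S,4S)-7-(tert-butyldimethylsilyloxy)-2-[2,2-dimethyl-8-(3-methylbut-2-enyl)-2H-chromen-6-yl]-4-methoxy-8-(3-methylbut-2-enyl)chroman | CC(C)=CCc1cc([C@@H]2C[C@H](OC)c3ccc(O[Si](C)(C)C(C)(C)C)c(CC=C(C)C)c3O2)cc2c1OC(C)(C)C=C2 | intermediate
15 | (2S)-7-(tert-butyldimethylsilyloxy)-2-[2,2-dimethyl-8-(3-methylbut-2-enyl)-2H-chromen-6-yl]-8-(3-methylbut-2-enyl)chroman-4-one | CC(C)=CCc1cc([C@@H]2CC(=O)c3ccc(O[Si](C)(C)C(C)(C)C)c(CC=C(C)C)c3O2)cc2c1OC(C)(C)C=C2 | intermediate
16 | (2S)-7-hydroxy-2-[2,2-dimethyl-8-(3-methylbut-2-enyl)-2H-chromen-6-yl]-8-(3-methylbut-2-enyl)chroman-4-one (CNP0110366.1) | CC(C)=CCc1cc([C@@H]2CC(=O)c3ccc(O)c(CC=C(C)C)c3O2)cc2c1OC(C)(C)C=C2 | target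

**Step count**

Total step count: 9.
Longest linear sequence: 7 (steps 1–4, then 7–9).

**Steps most likely to fail**

**Step 7.**
- What may go wrong:
  - Facial selectivity may be poor, because the styrene is held only through the ion pair and not by a hydrogen bond.
  - Endo/exo control may be incomplete.
  - Turnover may be slow with the weak acid.
  - The ortho-prenylphenol may cyclise under acid, or the styrene may oligomerise.
- Fallback: the stereocentre is obtained by kinetic resolution instead of by the cycloaddition.
  - The fallback sets out from 10, 7 and 11. The known racemic three-component cycloaddition under an achiral acid (diphenyl phosphate, CH2Cl2, 0 °C) passes through 12 and 13 and gives the racemic cis-4-methoxyflavan F1.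
  - DDQ oxidation as in step 8 gives the racemic silyl-protected flavanone F2.
  - Asymmetric transfer hydrogenation follows, with Cp*RhCl[(R,R)-TsDPEN] and HCO2H/Et3N in EtOAc, stopped near half conversion. It should reduce the 2R enantiomer to the (2R,4R)-cis-flavan-4-ol F3 and leave the 2S ketone.
  - Chromatography then returns the route to 15.

**Step 8.**
- What may go wrong: hydride abstraction may compete at the benzylic-allylic CH2 groups of the prenyl chains or at C2–H, and the enol ether stage may be over-oxidised.
- Fallback: the oxidation is split into a solvolysis and an alcohol oxidation.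
  - The fallback sets out from 14. PPTS in acetone/H2O at 40 °C exchanges the methoxy group for hydroxyl through the C4 benzylic cation and gives the (2S)-flavan-4-ol F4 as a mixture of C4 epimers.
  - Dess–Martin periodinane with NaHCO3 in CH2Cl2 oxidises both epimers, which brings the route back to 15.

**Step 5.**
- What may go wrong: regioselectivity may be low, since O-alkylation, C5-alkylation and double alkylation compete with attack at C3.
- Fallback: the prenyl group is delivered by a sigmatropic shift.
  - The fallback sets out from 8. The non-chelated 4-OH is etherified with 4 (DBU, catalytic CuCl2·2H2O, MeCN, 0 °C) to give the 4-O-(1,1-dimethylpropargyl) ether F5.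
  - Semihydrogenation (H2, Pd/CaCO3 poisoned with Pb(OAc)2, quinoline, EtOAc, rt) gives the 4-O-(1,1-dimethylallyl) ether F6.
  - An aromatic Claisen rearrangement (PhNEt2, 150 °C) follows. The chelated hydroxy-aldehyde directs it to C3, and the route comes back at 9.

Further compounds
F1 | step 7 | racemic (2S*,4S*)-cis-4-methoxyflavan silyl ether, both enantiomers written | CC(C)=CCc1cc([C@@H]2C[C@H](OC)c3ccc(O[Si](C)(C)C(C)(C)C)c(CC=C(C)C)c3O2)cc2c1OC(C)(C)C=C2.CC(C)=CCc1cc([C@H]2C[C@@H](OC)c3ccc(O[Si](C)(C)C(C)(C)C)c(CC=C(C)C)c3O2)cc2c1OC(C)(C)C=C2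
F2 | step 7 | racemic 7-silyloxyflavanone, both enantiomers written | CC(C)=CCc1cc([C@@H]2CC(=O)c3ccc(O[Si](C)(C)C(C)(C)C)c(CC=C(C)C)c3O2)cc2c1OC(C)(C)C=C2.CC(C)=CCc1cc([C@H]2CC(=O)c3ccc(O[Si](C)(C)C(C)(C)C)c(CC=C(C)C)c3O2)cc2c1OC(C)(C)C=C2
F3 | step 7 | (2R,4R)-cis-7-(tert-butyldimethylsilyloxy)flavan-4-ol of the same substitution pattern | CC(C)=CCc1cc([C@H]2C[C@@H](O)c3ccc(O[Si](C)(C)C(C)(C)C)c(CC=C(C)C)c3O2)cc2c1OC(C)(C)C=C2
F4 | step 8 | (2S)-7-(tert-butyldimethylsilyloxy)flavan-4-ol of the same substitution pattern, mixture of C4 epimers | CC(C)=CCc1cc([C@@H]2CC(O)c3ccc(O[Si](C)(C)C(C)(C)C)c(CC=C(C)C)c3O2)cc2c1OC(C)(C)C=C2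
F5 | step 5 | 2-hydroxy-4-[(2-methylbut-3-yn-2-yl)oxy]benzaldehyde | O=Cc1ccc(OC(C)(C)C#C)cc1O
F6 | step 5 | 2-hydroxy-4-[(2-methylbut-3-en-2-yl)oxy]benzaldehyde | O=Cc1ccc(OC(C)(C)C=C)cc1O
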